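The carbocyclic ring A (C4a, C5, C6, C7, C8, C8a; isochromene numbering) is disconnected at the C8–C8a bond. C8a is the γ-carbon of the C6 enone and C8 is the carbonyl next to the quaternary C7 carbinol, so a vinylogous Dieckmann closure is possible. The γ-dienolate of an open-chain enynone attacks the lactone carbonyl of a lactate-derived dioxolanone that carries C7 in enantiopure form. In one operation ring A closes, pivalaldehyde is expelled, the C7 oxygen is unmasked and either C4a=C5 geometry converges on one product. The precursor is a C5=C4a enone bearing an acetal (C1), an alkyne (C3–C4) and the dioxolanone (C7, C8).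

Key step: step 10

Numbering: C1 (OCH=), O2, C3 (bears the dienyl chain), C4, C4a, C5 (Cl), C6 (C=O), C7 (quaternary), C8 (C=O), C8a; ring A is the carbocycle, ring B the pyran; C13 is the side-chain stereocentre.

Assumption: 4,4-diethoxybut-1-yne (8) is taken as a catalogue compound; (R)-lactic acid and (S)-2-methylbutan-1-ol are used as the enantiopure commercial materials.

Step 1
Reactants: 1 (S)-2-methylbutan-1-ol
Product: 2 (S)-2-methylbutanal
Conditions: TEMPO (1 mol%), KBr (10 mol%), NaOCl, CH2Cl2/H2O (pH 9.5), 0 °C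
Reagents that add atoms: none
Why: The TEMPO/hypochlorite oxidation of a primary alcohol stops at the aldehyde and, being fast at 0 °C and near-neutral pH, should not enolise the α-stereocentre, which comes unchanged from 1.

Step 2
Reactants: 2 (S)-2-methylbutanal
Product: 3 (2E,4S)-2,4-dimethylhex-2-enal
Conditions: Ph3P=C(Me)CHO, toluene, 85 °C
Reagents that add atoms: 2-(triphenylphosphoranylidene)propanal, CC(C=O)=P(c1ccccc1)(c1ccccc1)c1ccccc1
Why: The Wittig reaction of a stabilised formyl ylide should give the (E)-2-methyl enal under thermodynamic control, and its neutral conditions leave the adjacent stereocentre untouched.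

Step 3
Reactants: 3 (2E,4S)-2,4-dimethylhex-2-enal
Product: 5 (3E,5E,7S)-5,7-dimethylnona-3,5-dien-1-yne, via trimethylsilyl dienyne 4 (not isolated)
Conditions: (EtO)2P(O)CH2C≡CSiMe3, NaN(SiMe3)2, THF, −78 °C to rt; then K2CO3 (cat.), MeOH, rt
Reagents that add atoms: diethyl [3-(trimethylsilyl)prop-2-yn-1-yl]phosphonate, CCOP(=O)(CC#C[Si](C)(C)C)OCC
Why: The Horner–Wadsworth–Emmons reaction of the preformed propargylic phosphonate anion adds to the aldehyde faster than it deprotonates the γ-CH, should give the (E)-enyne, and methanolysis of the C–Si bond in the same flask frees the terminal alkyne.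

Step 4
Reactants: 6 (R)-lactic acid
Product: 7 (2R,5R)-2-tert-butyl-5-methyl-1,3-dioxolan-4-one
Conditions: t-BuCHO, p-TsOH (cat.), H2SO4 (cat.), pentane, reflux (Dean–Stark); crystallisation at −78 °C
Reagents that add atoms: pivalaldehyde, CC(C)(C)C=O
Why: Acid-catalysed acetalisation (first stage of self-regeneration of stereocentres) keeps C5 from 6 and sets the acetal carbon under thermodynamic control cis to the methyl group, the cis isomer being purified by crystallisation.

Step 5
Reactants: 8 4,4-diethoxybut-1-yne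
Product: 9 2-(prop-2-yn-1-yl)-1,3-dioxolane
Conditions: HOCH2CH2OH, p-TsOH (cat.), 80 °C, EtOH distilled off
Reagents that add atoms: ethane-1,2-diol, OCCO
Why: Transacetalisation driven by removal of ethanol installs a cyclic acetal, chosen because any β-alkoxide opening under the base of step 10 stays tethered and reversible.

Step 6
Reactants: 9 2-(prop-2-yn-1-yl)-1,3-dioxolane
Product: 10 4-(1,3-dioxolan-2-yl)but-2-ynal
Conditions: n-BuLi, THF, −78 °C; DMF, −78 to 0 °C; inverse quench into 10% aq. KH2PO4
Reagents that add atoms: N,N-dimethylformamide, CN(C)C=O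
Why: Formylation of the lithium acetylide with DMF is a standard ynal synthesis, and the inverse phosphate quench keeps liberated dimethylamine from adding to the ynal.

Step 7
Reactants: 7 (2R,5R)-2-tert-butyl-5-methyl-1,3-dioxolan-4-one, 10 4-(1,3-dioxolan-2-yl)but-2-ynal
Product: 11 (2R,5S)-2-tert-butyl-5-[4-(1,3-dioxolan-2-yl)-1-hydroxybut-2-yn-1-yl]-5-methyl-1,3-dioxolan-4-one (both carbinol epimers)
Conditions: LiN(i-Pr)2, THF, −78 °C; then 10, −78 °C; aq. NH4Cl
Reagents that add atoms: none
Why: In this aldol addition the ynal is attacked 1,2 by the dioxolanone lithium enolate on the face anti to the tert-butyl group, which sets the quaternary centre (future C7) with retention of the lactate configuration; the uncontrolled carbinol centre is erased in step 8.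

Step 8
Reactants: 11 (2R,5S)-2-tert-butyl-5-[4-(1,3-dioxolan-2-yl)-1-hydroxybut-2-yn-1-yl]-5-methyl-1,3-dioxolan-4-one
Product: 12 (2R,5S)-2-tert-butyl-5-[4-(1,3-dioxolan-2-yl)but-2-ynoyl]-5-methyl-1,3-dioxolan-4-one
Conditions: Dess–Martin periodinane, NaHCO3, CH2Cl2, 0 °C to rt
Reagents that add atoms: none
Why: Dess–Martin oxidation converts the propargylic alcohol to the ynone under buffered, non-basic conditions that spare both acetals and the non-enolisable quaternary centre.

Step 9
Reactants: 12 (2R,5S)-2-tert-butyl-5-[4-(1,3-dioxolan-2-yl)but-2-ynoyl]-5-methyl-1,3-dioxolan-4-one, 5 (3E,5E,7S)-5,7-dimethylnona-3,5-dien-1-yne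
Product: 13 (2R,5S)-2-tert-butyl-5-[(2E,6E,8E,10S)-3-(1,3-dioxolan-2-ylmethyl)-8,10-dimethyldodeca-2,6,8-trien-4-ynoyl]-5-methyl-1,3-dioxolan-4-one
Conditions: Pd(OAc)2 (5 mol%), tris(2,6-dimethoxyphenyl)phosphine (5 mol%), THF, rt
Reagents that add atoms: none
Why: In this palladium-catalysed donor–acceptor alkyne cross-coupling (hydroalkynylation of an ynone), syn carbopalladation places the alkynyl group on the β-carbon and hydrogen on the α-carbon, which should give the (E)-enynone with the CH2–acetal arm cis to the acyl group.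

Step 10
Reactants: 13 (2R,5S)-2-tert-butyl-5-[(2E,6E,8E,10S)-3-(1,3-dioxolan-2-ylmethyl)-8,10-dimethyldodeca-2,6,8-trien-4-ynoyl]-5-methyl-1,3-dioxolan-4-one
Product: 16 (6R)-3-[(3E,5E,7S)-5,7-dimethylnona-3,5-dien-1-yn-1-yl]-4-(1,3-dioxolan-2-yl)-5,6-dihydroxy-6-methylcyclohexa-2,4-dien-1-one, via potassium dienolate 14 (not isolated), via ring-closed hemiacetal alkoxide 15 (not isolated)
Conditions: KN(SiMe3)2 (2.5 equiv), THF (0.02 M), −78 to 0 °C; aq. NH4Cl, 0 °C
Reagents that add atoms: none
Why: KN(SiMe3)2 removes a C8a–H (γ to the C6 ketone) to give the cross-conjugated dienolate 14, whose γ-carbon C8a adds to the lactone carbonyl C8; the adduct collapses to the hemiacetal alkoxide 15, which loses pivalaldehyde to free the C7 alkoxide, and the new 1,3-dione is deprotonated at once, which makes the sequence irreversible. The closest known reaction type is the Dieckmann (intramolecular Claisen) cyclisation of keto esters to cyclohexane-1,3-diones, here in its vinylogous form with γ-acylation of a dienolate. Ring A (C4a, C5, C6, C7, C8, C8a) closes in the 6-(enolendo)-exo-trig mode and no other ring forms in this step. No new stereocentre is created (C8a ends as an enol carbon), C7 is quaternary and non-enolisable so the configuration from step 7 is carried through, and C13 is shielded because the substrate exists as an enolate while base is present. The step needs acylation at C8a rather than C4 or C5 and needs C7 and C4a cis on the enolate C6=C5 bond: the alkyne at C4 removes the competing acidic CH2, attack through C5 would give a four-membered ring, and the cisoid dienolate should be reached from either C4a=C5 isomer by proton exchange with HN(SiMe3)2 and by reversible, tethered β-alkoxide opening and reclosure of the dioxolane. The acylal character of the dioxolanone makes C8 a better acyl donor than a simple ester and keeps the C7 oxygen masked until the ring is closed, which avoids an acyloin shift of a free α-hydroxy β-keto ester.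

Step 11
Reactants: 16 (6R)-3-[(3E,5E,7S)-5,7-dimethylnona-3,5-dien-1-yn-1-yl]-4-(1,3-dioxolan-2-yl)-5,6-dihydroxy-6-methylcyclohexa-2,4-dien-1-one
Product: 18 (7S)-3-[(1E,3E,5S)-3,5-dimethylhepta-1,3-dien-1-yl]-7-hydroxy-7-methyl-6H-isochromene-6,8(7H)-dione, via formyl vinylogous acid 17 (not isolated)
Conditions: 1 M aq. HCl/THF, rt; extraction; then CuI (10 mol%), i-Pr2NEt, CH2Cl2, rt
Reagents that add atoms: water, O
Why: Hydrolysis of the enol-activated acetal gives the formyl vinylogous acid, whose enol oxygen should add 6-endo-dig to the enone-conjugated alkyne under CuI catalysis (cycloisomerisation of an alkynyl formyl quinol) to close ring B, with C7 untouched.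

Step 12
Reactants: 18 (7S)-3-[(1E,3E,5S)-3,5-dimethylhepta-1,3-dien-1-yl]-7-hydroxy-7-methyl-6H-isochromene-6,8(7H)-dione
Product: 19 (7S)-3-[(1E,3E,5S)-3,5-dimethylhepta-1,3-dien-1-yl]-7-methyl-6,8-dioxo-7,8-dihydro-6H-isochromen-7-yl propanoate
Conditions: (EtCO)2O, Et3N, DMAP (cat.), CH2Cl2, 0 °C to rt
Reagents that add atoms: propanoic anhydride, CCC(=O)OC(=O)CC
Why: DMAP-catalysed acylation esterifies the tertiary C7 alcohol, the only hydroxyl group, as is usual for 7-hydroxy azaphilones.

Step 13
Reactants: 19 (7S)-3-[(1E,3E,5S)-3,5-dimethylhepta-1,3-dien-1-yl]-7-methyl-6,8-dioxo-7,8-dihydro-6H-isochromen-7-yl propanoate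
Product: 20 sclerketide B, (7R)-5-chloro-3-[(1E,3E,5S)-3,5-dimethylhepta-1,3-dien-1-yl]-7-methyl-6,8-dioxo-7,8-dihydro-6H-isochromen-7-yl propanoate
Conditions: N-chlorosuccinimide (1.05 equiv), MeCN, rt, dark
Reagents that add atoms: N-chlorosuccinimide, O=C1CCC(=O)N1Cl
Why: Electrophilic chlorination should occur at C5, the nucleophilic terminus of the O2–C3=C4–C4a=C5 dienol ether; the C7 descriptor changes from S to R only because the new chlorine reorders the priorities, not because the centre is touched.

Compound list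
1 | (S)-2-methylbutan-1-ol | OC[C@@H](C)CC | starting material
2 | (S)-2-methylbutanal | O=C[C@@H](C)CC | intermediate
3 | (2E,4S)-2,4-dimethylhex-2-enal | O=C/C(C)=C/[C@@H](C)CC | intermediate
4 | trimethyl[(3E,5E,7S)-5,7-dimethylnona-3,5-dien-1-yn-1-yl]silane | C[Si](C)(C)C#C/C=C/C(C)=C/[C@@H](C)CC | intermediate
5 | (3E,5E,7S)-5,7-dimethylnona-3,5-dien-1-yne | C#C/C=C/C(C)=C/[C@@H](C)CC | intermediate
6 | (R)-lactic acid | C[C@@H](O)C(=O)O | starting material
7 | (2R,5R)-2-tert-butyl-5-methyl-1,3-dioxolan-4-one (cis) | C[C@H]1O[C@@H](C(C)(C)C)OC1=O | intermediate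
8 | 4,4-diethoxybut-1-yne | CCOC(CC#C)OCC | starting material
9 | 2-(prop-2-yn-1-yl)-1,3-dioxolane | C#CCC1OCCO1 | intermediate
10 | 4-(1,3-dioxolan-2-yl)but-2-ynal | O=CC#CCC1OCCO1 | intermediate
11 | (2R,5S)-2-tert-butyl-5-[4-(1,3-dioxolan-2-yl)-1-hydroxybut-2-yn-1-yl]-5-methyl-1,3-dioxolan-4-one (carbinol epimers) | C[C@@]1(C(O)C#CCC2OCCO2)O[C@@H](C(C)(C)C)OC1=O | intermediate
12 | (2R,5S)-2-tert-butyl-5-[4-(1,3-dioxolan-2-yl)but-2-ynoyl]-5-methyl-1,3-dioxolan-4-one | C[C@@]1(C(=O)C#CCC2OCCO2)O[C@@H](C(C)(C)C)OC1=O | intermediate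
13 | (2R,5S)-2-tert-butyl-5-[(2E,6E,8E,10S)-3-(1,3-dioxolan-2-ylmethyl)-8,10-dimethyldodeca-2,6,8-trien-4-ynoyl]-5-methyl-1,3-dioxolan-4-one | C[C@@]1(C(=O)/C=C(\CC2OCCO2)/C#C/C=C/C(C)=C/[C@@H](C)CC)O[C@@H](C(C)(C)C)OC1=O | intermediate
14 | potassium dienolate of 13 (deprotonated at the CH2 next to the dioxolane; enolate geometries not fixed) | C[C@@]1(C([O-])=CC(C#C/C=C/C(C)=C/[C@@H](C)CC)=CC2OCCO2)O[C@@H](C(C)(C)C)OC1=O.[K+] | intermediate
15 | potassium salt of the ring-closed triketone carrying the pivalaldehyde hemiacetal on the C7 oxygen | C[C@]1(OC([O-])C(C)(C)C)C(=O)C=C(C#C/C=C/C(C)=C/[C@@H](C)CC)C(C2OCCO2)C1=O.[K+] | intermediate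
16 | (6R)-3-[(3E,5E,7S)-5,7-dimethylnona-3,5-dien-1-yn-1-yl]-4-(1,3-dioxolan-2-yl)-5,6-dihydroxy-6-methylcyclohexa-2,4-dien-1-one | C[C@]1(O)C(=O)C=C(C#C/C=C/C(C)=C/[C@@H](C)CC)C(C2OCCO2)=C1O | intermediate
17 | (5R)-2-[(3E,5E,7S)-5,7-dimethylnona-3,5-dien-1-yn-1-yl]-5,6-dihydroxy-5-methyl-4-oxocyclohexa-1(6),2-diene-1-carbaldehyde | C[C@]1(O)C(=O)C=C(C#C/C=C/C(C)=C/[C@@H](C)CC)C(C=O)=C1O | intermediate
18 | (7S)-3-[(1E,3E,5S)-3,5-dimethylhepta-1,3-dien-1-yl]-7-hydroxy-7-methyl-6H-isochromene-6,8(7H)-dione | O[C@]1(C)C(=O)C2=COC(/C=C/C(C)=C/[C@@H](C)CC)=CC2=CC1=O | intermediate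
19 | (7S)-3-[(1E,3E,5S)-3,5-dimethylhepta-1,3-dien-1-yl]-7-methyl-6,8-dioxo-7,8-dihydro-6H-isochromen-7-yl propanoate | CCC(=O)O[C@]1(C)C(=O)C2=COC(/C=C/C(C)=C/[C@@H](C)CC)=CC2=CC1=O | intermediate
20 | sclerketide B, (7R)-5-chloro-3-[(1E,3E,5S)-3,5-dimethylhepta-1,3-dien-1-yl]-7-methyl-6,8-dioxo-7,8-dihydro-6H-isochromen-7-yl propanoate | CCC(=O)O[C@]1(C)C(=O)C2=COC(/C=C/C(C)=C/[C@@H](C)CC)=CC2=C(Cl)C1=O | target

Total step count: 13

Longest linear sequence: 9 steps (8 → 9 → 10 → 11 → 12 → 13 → 16 → 18 → 19 → 20; steps 5 to 13)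

Steps most likely to fail

Step 10. The dienolate may fail to reach the cisoid geometry needed for ring closure before unproductive processes take over: β-opening of the acetal without reclosure, aldol capture of the released pivalaldehyde, or deprotonation at the remote C13 position with erosion of its configuration. The fallback sets out from 13 and replaces the hard dienolate by a soft, chelated enolate. Mild hydrolysis of the dioxolane (pyridinium p-toluenesulfonate, wet acetone, 50 °C; the acylal of the dioxolanone is expected to survive) should give the keto aldehyde (2R,5S)-2-tert-butyl-5-[(2E,6E,8E,10S)-8,10-dimethyl-3-(2-oxoethyl)dodeca-2,6,8-trien-4-ynoyl]-5-methyl-1,3-dioxolan-4-one F1. Soft enolisation of its vinylogous β-keto aldehyde unit with MgBr2·OEt2 and i-Pr2NEt (CH2Cl2, 0 °C to rt) should then let C8a acylate on the same lactone carbonyl in a magnesium-templated Claisen-type closure with loss of pivalaldehyde. This gives 17 directly, which is closed with CuI and i-Pr2NEt as in step 11, so the fallback comes back to the route at 18.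

Step 9. The basic phosphine may isomerise the skipped ynone to an allenyl or dienyl ketone, or the donor alkyne may dimerise, before the cross-addition takes place. The fallback sets out from 12 and builds the C4a–C4 bond by a halide coupling instead. Anti hydroiodination (NaI, AcOH, MeCN, rt) should give the β-iodo enone (2R,5S)-2-tert-butyl-5-[(2Z)-4-(1,3-dioxolan-2-yl)-3-iodobut-2-enoyl]-5-methyl-1,3-dioxolan-4-one F2. Sonogashira coupling of F2 with 5 (PdCl2(PPh3)2, CuI, Et3N, THF, rt) should give, with retention, the geometric isomer (2R,5S)-2-tert-butyl-5-[(2Z,6E,8E,10S)-3-(1,3-dioxolan-2-ylmethyl)-8,10-dimethyldodeca-2,6,8-trien-4-ynoyl]-5-methyl-1,3-dioxolan-4-one F3. Because the dienolate of step 10 no longer has a C4a=C5 double bond, F3 should converge on the same ring-closed product under the conditions of step 10, so the fallback comes back to the route at 16.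

Step 3. The olefination may give incomplete E-selectivity at the new double bond, or the propargyl/allenyl phosphonate anion may deliver allenic by-products, and the volatile dienyne may be lost on isolation. The fallback sets out from 3 and separates the two bond formations. Takai olefination (CrCl2, CHI3, THF, 0 °C) should give the (E)-dienyl iodide (1E,3E,5S)-1-iodo-3,5-dimethylhepta-1,3-diene F4. Sonogashira coupling of F4 with ethynyltrimethylsilane (PdCl2(PPh3)2, CuI, Et3N, rt) then gives the silyl dienyne, so the fallback comes back to the route at 4, which is desilylated with K2CO3 in MeOH to 5 as in step 3.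

Further compounds
F1 | step 10 | (2R,5S)-2-tert-butyl-5-[(2E,6E,8E,10S)-8,10-dimethyl-3-(2-oxoethyl)dodeca-2,6,8-trien-4-ynoyl]-5-methyl-1,3-dioxolan-4-one | C[C@@]1(C(=O)/C=C(\CC=O)/C#C/C=C/C(C)=C/[C@@H](C)CC)O[C@@H](C(C)(C)C)OC1=O
F2 | step 9 | (2R,5S)-2-tert-butyl-5-[(2Z)-4-(1,3-dioxolan-2-yl)-3-iodobut-2-enoyl]-5-methyl-1,3-dioxolan-4-one | C[C@@]1(C(=O)/C=C(\I)CC2OCCO2)O[C@@H](C(C)(C)C)OC1=O
F3 | step 9 | (2R,5S)-2-tert-butyl-5-[(2Z,6E,8E,10S)-3-(1,3-dioxolan-2-ylmethyl)-8,10-dimethyldodeca-2,6,8-trien-4-ynoyl]-5-methyl-1,3-dioxolan-4-one | C[C@@]1(C(=O)/C=C(/CC2OCCO2)\C#C/C=C/C(C)=C/[C@@H](C)CC)O[C@@H](C(C)(C)C)OC1=O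
F4 | step 3 | (1E,3E,5S)-1-iodo-3,5-dimethylhepta-1,3-diene | I/C=C/C(C)=C/[C@@H](C)CC
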